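**Retrosynthetic overview**
- The dienal C2'=C3' bond is cut by an aldol condensation between a ring-bound CH2CHO arm and (E)-4-hydroxy-4-methylpent-2-enal (from cross-metathesis).
- Key step: the ring CHO and that CH2CHO arm are treated as the two arms of one 3-substituted glutaraldehyde; a desymmetrizing intramolecular aldol of one arm onto a cyclohexanone closes the seven-membered ring and sets C1, C2 and C3 together.
- The glutaraldehyde is unmasked by ozonolysis of a cyclopent-3-enyl group.
- The quaternary methyl carbon comes from Me2CuLi addition anti to a silyloxy group whose configuration is set by CBS reduction; the chain is attached by B-alkyl Suzuki coupling.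
- Ring order: the six-membered ring is bought; the seven-membered ring (bicyclo[4.3.1]decane) is formed by the aldol.

Assumption: 2-(cyclopent-3-en-1-yl)acetic acid, 1,4-dioxaspiro[4.5]dec-6-en-8-one, 2-methylbut-3-en-2-ol and (E)-but-2-enal are taken as catalogue compounds; core locants are C1 (carbinol bridgehead), C2 (CHO), C3 (side chain), C6 (methyl bridgehead), C7 (CHOH), C10 (one-carbon bridge).

**Route**

Step 1
Reactants: 1 2-(cyclopent-3-en-1-yl)acetic acid
Product: 2 2-(cyclopent-3-en-1-yl)ethan-1-ol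
Conditions: LiAlH4, THF, 0 °C to reflux; then H2O, aq NaOH
Reagents that add atoms: none
Why: Hydride reduction of the carboxylic acid with LiAlH4 gives the primary alcohol and leaves the isolated ring alkene untouched.

Step 2
Reactants: 2 2-(cyclopent-3-en-1-yl)ethan-1-ol
Product: 3 4-(2-iodoethyl)cyclopent-1-ene
Conditions: I2, PPh3, imidazole, CH2Cl2, 0 to 23 °C
Reagents that add atoms: iodine, II
Why: Appel-type iodination converts the primary alcohol into the iodide by displacement of the alkoxyphosphonium ion, the alkene being inert.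

Step 3
Reactants: 4 1,4-dioxaspiro[4.5]dec-6-en-8-one
Product: 5 7-iodo-1,4-dioxaspiro[4.5]dec-6-en-8-one
Conditions: I2, pyridine, CH2Cl2, 0 to 23 °C
Reagents that add atoms: iodine, II
Why: α-Iodination of the enone by pyridine conjugate addition, iodination of the enolate and elimination (Baylis–Hillman-type mechanism) proceeds under non-acidic conditions that keep the ketal.

Step 4
Reactants: 5 7-iodo-1,4-dioxaspiro[4.5]dec-6-en-8-one
Product: 6 (8R)-7-iodo-1,4-dioxaspiro[4.5]dec-6-en-8-ol
Conditions: (S)-2-methyl-CBS-oxazaborolidine (15 mol %), BH3·SMe2, THF, −20 °C; then MeOH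
Reagents that add atoms: none
Why: Corey–Bakshi–Shibata reduction in which the α-iodovinyl group acts as the large substituent, so the (S)-catalyst delivers hydride to give the (8R)-allylic alcohol (future C7) by 1,2-reduction.

Step 5
Reactants: 3 4-(2-iodoethyl)cyclopent-1-ene; 6 (8R)-7-iodo-1,4-dioxaspiro[4.5]dec-6-en-8-ol
Product: 10 (4R)-3-[2-(cyclopent-3-en-1-yl)ethyl]-4-hydroxycyclohex-2-en-1-one, via alkyllithium 7 (not isolated), via borate complex 8 (not isolated), via ketal alcohol 9 (not isolated)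
Conditions: 3, t-BuLi (2.1 equiv), Et2O, −78 °C; B-methoxy-9-BBN, THF, −78 to 23 °C; then 6, Pd(dppf)Cl2 (5 mol %), AsPh3 (5 mol %), aq K3PO4, DMF, 23 °C; then PPTS (cat.), acetone–H2O, 23 °C
Reagents that add atoms: water, O
Why: Iodine–lithium exchange at −78 °C (too cold for 5-exo carbolithiation), capture as the B-alkyl-9-BBN borate and B-alkyl Suzuki–Miyaura coupling with the vinyl iodide attach the chain without touching the carbinol centre, and the allylic ketal is then hydrolysed to the conjugated enone.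

Step 6
Reactants: 10 (4R)-3-[2-(cyclopent-3-en-1-yl)ethyl]-4-hydroxycyclohex-2-en-1-one
Product: 11 (4R)-3-[2-(cyclopent-3-en-1-yl)ethyl]-4-[(triethylsilyl)oxy]cyclohex-2-en-1-one
Conditions: Et3SiCl, imidazole, CH2Cl2, 0 °C
Reagents that add atoms: chlorotriethylsilane, CC[Si](Cl)(CC)CC
Why: Imidazole-mediated silylation protects the secondary alcohol and provides the bulky γ-substituent that will shield one face of the enone.

Step 7
Reactants: 11 (4R)-3-[2-(cyclopent-3-en-1-yl)ethyl]-4-[(triethylsilyl)oxy]cyclohex-2-en-1-one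
Product: 13 (3S,4R)-3-[2-(cyclopent-3-en-1-yl)ethyl]-3-methyl-4-[(triethylsilyl)oxy]cyclohexan-1-one, via silyl enol ether 12 (not isolated)
Conditions: MeLi, CuI, Et2O, 0 °C; then 11, Me3SiCl, THF–Et2O, −78 to −30 °C; aq NH4Cl; then K2CO3 (cat.), MeOH, 0 °C
Reagents that add atoms: lithium dimethylcuprate Me2CuLi, [Li+].C[Cu-]C, made in the flask from methyllithium, [Li]C, and CuI, [Cu]I
Why: Me3SiCl-accelerated cuprate conjugate addition to the β,β-disubstituted enone occurs anti to the adjacent silyloxy group, as is known for 4-silyloxycyclohex-2-enones, creating the quaternary centre (future C6) with methyl trans to oxygen, and the silyl enol ether is removed by methanolysis.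

Step 8
Reactants: 13 (3S,4R)-3-[2-(cyclopent-3-en-1-yl)ethyl]-3-methyl-4-[(triethylsilyl)oxy]cyclohexan-1-one
Product: 15 3-{2-[(1S,2R)-1-methyl-5-oxo-2-[(triethylsilyl)oxy]cyclohexyl]ethyl}pentanedial, via secondary ozonide 14 (not isolated)
Conditions: O3, CH2Cl2, −78 °C; then PPh3, −78 to 23 °C
Reagents that add atoms: ozone, [O-][O+]=O
Why: Ozonolysis with reductive work-up cleaves the only C=C bond and unmasks the cyclopentene as a 3-substituted glutaraldehyde whose two identical CH2CHO arms are the latent C2–CHO and C3–CH2CHO units.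

Step 9
Reactants: 15 3-{2-[(1S,2R)-1-methyl-5-oxo-2-[(triethylsilyl)oxy]cyclohexyl]ethyl}pentanedial
Product: 16 (1R,2R,3R,6S,7R)-1-hydroxy-6-methyl-3-(2-oxoethyl)-7-[(triethylsilyl)oxy]bicyclo[4.3.1]decane-2-carbaldehyde
Conditions: pyrrolidine (0.3 equiv), AcOH (0.3 equiv), CH2Cl2 (0.01 M), 23 °C
Reagents that add atoms: none
Why: Proposed new method: the enamine of either aldehyde arm can add (7-enolexo) to the ring ketone only on the face carrying the axial chain, and since this enamine aldol is reversible, C2 is epimerizable and dehydration would need a strained bridgehead enal, the mixture should funnel to the isomer with the C2 formyl and C3 CH2CHO groups both pseudo-equatorial and trans, which fixes C1, C2 and C3 as in the target; the closest known reaction type is the amine-catalysed intramolecular aldol of dicarbonyls (Hajos–Parrish and 6-enolexo aldolizations), extended here to a bridged seven-membered ring with selection between two arms.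

Step 10
Reactants: 17 2-methylbut-3-en-2-ol; 18 (E)-but-2-enal
Product: 19 (E)-4-hydroxy-4-methylpent-2-enal
Conditions: second-generation Grubbs catalyst (3 mol %), 18 (3 equiv), CH2Cl2, 40 °C
Reagents that add atoms: none
Why: Olefin cross-metathesis of the tertiary allylic alcohol with excess crotonaldehyde gives the (E)-enal under thermodynamic control with loss of propene.

Step 11
Reactants: 16 (1R,2R,3R,6S,7R)-1-hydroxy-6-methyl-3-(2-oxoethyl)-7-[(triethylsilyl)oxy]bicyclo[4.3.1]decane-2-carbaldehyde; 19 (E)-4-hydroxy-4-methylpent-2-enal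
Product: 20 (2E,4E)-2-[(1R,2R,3S,6S,7R)-2-formyl-1-hydroxy-6-methyl-7-[(triethylsilyl)oxy]bicyclo[4.3.1]decan-3-yl]-6-hydroxy-6-methylhepta-2,4-dienal
Conditions: 19 (3 equiv), pyrrolidine (0.2 equiv), PhCO2H (0.2 equiv), CH2Cl2, 23 to 40 °C
Reagents that add atoms: none
Why: Amine-catalysed crossed aldol condensation (enamine of the only CH2CHO group adds to the iminium ion of the non-enolizable, β-hindered enal, then elimination) gives the thermodynamically preferred (2E)-2-substituted dienal, while the α-branched C2 aldehyde cannot condense and the C3–H is not acidic.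

Step 12
Reactants: 20 (2E,4E)-2-[(1R,2R,3S,6S,7R)-2-formyl-1-hydroxy-6-methyl-7-[(triethylsilyl)oxy]bicyclo[4.3.1]decan-3-yl]-6-hydroxy-6-methylhepta-2,4-dienal
Product: 21 (2E,4E)-2-[(1R,2R,3S,6S,7R)-2-formyl-1,7-dihydroxy-6-methylbicyclo[4.3.1]decan-3-yl]-6-hydroxy-6-methylhepta-2,4-dienal
Conditions: HF·pyridine, pyridine, THF, 0 °C
Reagents that add atoms: none
Why: Buffered fluoride desilylation removes the triethylsilyl ether without base, so the β-hydroxy aldehyde (retro-aldol) and the dienal survive.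

**Compound list**
1 | 2-(cyclopent-3-en-1-yl)acetic acid | OC(=O)CC1CC=CC1 | starting material
2 | 2-(cyclopent-3-en-1-yl)ethan-1-ol | OCCC1CC=CC1 | intermediate
3 | 4-(2-iodoethyl)cyclopent-1-ene | ICCC1CC=CC1 | intermediate
4 | 1,4-dioxaspiro[4.5]dec-6-en-8-one | O=C1C=CC2(CC1)OCCO2 | starting material
5 | 7-iodo-1,4-dioxaspiro[4.5]dec-6-en-8-one | O=C1C(I)=CC2(CC1)OCCO2 | intermediate
6 | (8R)-7-iodo-1,4-dioxaspiro[4.5]dec-6-en-8-ol | IC1=CC2(OCCO2)CC[C@H]1O | intermediate
7 | [2-(cyclopent-3-en-1-yl)ethyl]lithium | [Li]CCC1CC=CC1 | intermediate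
8 | lithium 9-[2-(cyclopent-3-en-1-yl)ethyl]-9-methoxy-9-boranuidabicyclo[3.3.1]nonane | [Li+].CO[B-]1(CCC2CC=CC2)C3CCCC1CCC3 | intermediate
9 | (8R)-7-[2-(cyclopent-3-en-1-yl)ethyl]-1,4-dioxaspiro[4.5]dec-6-en-8-ol | C1=CCC(C1)CCC2=CC3(OCCO3)CC[C@H]2O | intermediate
10 | (4R)-3-[2-(cyclopent-3-en-1-yl)ethyl]-4-hydroxycyclohex-2-en-1-one | C1=CCC(C1)CCC2=CC(=O)CC[C@H]2O | intermediate
11 | (4R)-3-[2-(cyclopent-3-en-1-yl)ethyl]-4-[(triethylsilyl)oxy]cyclohex-2-en-1-one | C1=CCC(C1)CCC2=CC(=O)CC[C@H]2O[Si](CC)(CC)CC | intermediate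
12 | {[(3S,4R)-3-[2-(cyclopent-3-en-1-yl)ethyl]-3-methyl-4-[(triethylsilyl)oxy]cyclohex-1-en-1-yl]oxy}trimethylsilane | C1=CCC(C1)CC[C@@]2(C)C=C(O[Si](C)(C)C)CC[C@H]2O[Si](CC)(CC)CC | intermediate
13 | (3S,4R)-3-[2-(cyclopent-3-en-1-yl)ethyl]-3-methyl-4-[(triethylsilyl)oxy]cyclohexan-1-one | C1=CCC(C1)CC[C@@]2(C)CC(=O)CC[C@H]2O[Si](CC)(CC)CC | intermediate
14 | secondary ozonide of 13 (3-substituted 6,7,8-trioxabicyclo[3.2.1]octane, isomer mixture at the ozonide ring) | O1OC2CC(CC1O2)CC[C@@]3(C)CC(=O)CC[C@H]3O[Si](CC)(CC)CC | intermediate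
15 | 3-{2-[(1S,2R)-1-methyl-5-oxo-2-[(triethylsilyl)oxy]cyclohexyl]ethyl}pentanedial | O=CCC(CC=O)CC[C@@]1(C)CC(=O)CC[C@H]1O[Si](CC)(CC)CC | intermediate
16 | (1R,2R,3R,6S,7R)-1-hydroxy-6-methyl-3-(2-oxoethyl)-7-[(triethylsilyl)oxy]bicyclo[4.3.1]decane-2-carbaldehyde (C3 has the same spatial arrangement as 3S in 20 and 21; the descriptor differs by CIP priority only) | O=CC[C@H]1CC[C@@]2(C)C[C@](O)(CC[C@H]2O[Si](CC)(CC)CC)[C@@H]1C=O | intermediate
17 | 2-methylbut-3-en-2-ol | CC(C)(O)C=C | starting material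
18 | (E)-but-2-enal | C/C=C/C=O | starting material
19 | (E)-4-hydroxy-4-methylpent-2-enal | CC(C)(O)/C=C/C=O | intermediate
20 | (2E,4E)-2-[(1R,2R,3S,6S,7R)-2-formyl-1-hydroxy-6-methyl-7-[(triethylsilyl)oxy]bicyclo[4.3.1]decan-3-yl]-6-hydroxy-6-methylhepta-2,4-dienal | CC(C)(O)/C=C/C=C(/C=O)[C@H]1CC[C@@]2(C)C[C@](O)(CC[C@H]2O[Si](CC)(CC)CC)[C@@H]1C=O | intermediate
21 | (2E,4E)-2-[(1R,2R,3S,6S,7R)-2-formyl-1,7-dihydroxy-6-methylbicyclo[4.3.1]decan-3-yl]-6-hydroxy-6-methylhepta-2,4-dienal | CC(C)(O)/C=C/C=C(/C=O)[C@H]1CC[C@@]2(C)C[C@](O)(CC[C@H]2O)[C@@H]1C=O | target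

**Totals**
Total step count: 12.
Longest linear sequence: 9 steps (4 to 21 through steps 3, 4, 5, 6, 7, 8, 9, 11, 12; the branch from 1 through steps 1, 2, 5, 6, 7, 8, 9, 11, 12 is equally long).

**Steps most likely to fail and their fallbacks**

Step 9 (highest risk). The aldol onto a ketone may be thermodynamically unfavourable for a bridged seven-membered ring, or a ketone-enamine condensation onto an aldehyde may compete. The fallback sets out from 15 and comes back at 16. It moves the ring closure to the carboxylic oxidation level, where a chelated metal enolate adds irreversibly. Pinnick oxidation (NaClO2, NaH2PO4, 2-methylbut-2-ene, t-BuOH–H2O) gives 3-{2-[(1S,2R)-1-methyl-5-oxo-2-[(triethylsilyl)oxy]cyclohexyl]ethyl}pentanedioic acid F1. PhSH, EDC·HCl and DMAP give the bis(S-phenyl) dithioester F2. TiCl4 and Bu3N in CH2Cl2 at −78 °C enolize a thioester arm (more acidic than the ring ketone), and the titanium enolate closes onto the ketone to give the bicyclic β-hydroxy bis(thioester) F3; the arm is again chosen in the chair-like transition state. Fukuyama reduction (Et3SiH, Pd/C, acetone) turns both thioesters into aldehydes, and brief Et3N treatment equilibrates C2, giving 16.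

Step 11. Self-condensation of 16, reaction at the wrong aldehyde, or retro-aldol under amine catalysis could erode the yield. The fallback sets out from 16 and comes back at 20. It makes the side-chain C3'–C4' bond by Heck coupling instead of making C2'=C3' by condensation. α-Methylenation of the CH2CHO arm (aq CH2O, pyrrolidine and propionic acid as catalysts, i-PrOH, 45 °C) gives (1R,2R,3S,6S,7R)-1-hydroxy-6-methyl-3-(3-oxoprop-1-en-2-yl)-7-[(triethylsilyl)oxy]bicyclo[4.3.1]decane-2-carbaldehyde F4. Hydrozirconation–iodination of 2-methylbut-3-yn-2-ol (Cp2Zr(H)Cl, then I2) gives (E)-4-iodo-2-methylbut-3-en-2-ol F5. Heck reaction of F4 with F5 (Pd(OAc)2, Bu4NCl, NaHCO3, DMF, 40 °C) gives 20 with the (2E,4E) geometry.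

Step 7. The hindered enone may react slowly, or the anti selectivity may be eroded by the β-chain. The fallback sets out from 5 (with 3 as chain source) and comes back at 13. It exchanges the roles of the two substituents: methyl sits on the enone and the chain is delivered syn to a free alkoxide, instead of methyl being delivered anti to a silyl ether. Suzuki–Miyaura methylation of 5 (MeB(OH)2, Pd(dppf)Cl2, K2CO3, dioxane–H2O) gives 7-methyl-1,4-dioxaspiro[4.5]dec-6-en-8-one F6. The same CBS reduction gives (8R)-7-methyl-1,4-dioxaspiro[4.5]dec-6-en-8-ol F7. PPTS in wet acetone gives (4R)-4-hydroxy-3-methylcyclohex-2-en-1-one F8. 3 and Mg in Et2O give [2-(cyclopent-3-en-1-yl)ethyl]magnesium iodide F9, which is added to the magnesium alkoxide of F8 (pre-formed with t-BuMgCl, THF, −40 °C). The chain is delivered to the β-carbon on the oxygen-bearing face (alkoxide-directed conjugate addition) to give (3S,4R)-3-[2-(cyclopent-3-en-1-yl)ethyl]-4-hydroxy-3-methylcyclohexan-1-one F10. Et3SiCl and imidazole then give 13.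

Further compounds
F1 | step 9 | 3-{2-[(1S,2R)-1-methyl-5-oxo-2-[(triethylsilyl)oxy]cyclohexyl]ethyl}pentanedioic acid | OC(=O)CC(CC(=O)O)CC[C@@]1(C)CC(=O)CC[C@H]1O[Si](CC)(CC)CC
F2 | step 9 | S,S'-diphenyl 3-{2-[(1S,2R)-1-methyl-5-oxo-2-[(triethylsilyl)oxy]cyclohexyl]ethyl}pentanebis(thioate) | O=C(Sc1ccccc1)CC(CC(=O)Sc1ccccc1)CC[C@@]2(C)CC(=O)CC[C@H]2O[Si](CC)(CC)CC
F3 | step 9 | S-phenyl (1R,2R,3R,6S,7R)-1-hydroxy-6-methyl-3-[2-oxo-2-(phenylsulfanyl)ethyl]-7-[(triethylsilyl)oxy]bicyclo[4.3.1]decane-2-carbothioate | O=C(Sc3ccccc3)C[C@H]1CC[C@@]2(C)C[C@](O)(CC[C@H]2O[Si](CC)(CC)CC)[C@@H]1C(=O)Sc4ccccc4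
F4 | step 11 | (1R,2R,3S,6S,7R)-1-hydroxy-6-methyl-3-(3-oxoprop-1-en-2-yl)-7-[(triethylsilyl)oxy]bicyclo[4.3.1]decane-2-carbaldehyde | C=C(C=O)[C@H]1CC[C@@]2(C)C[C@](O)(CC[C@H]2O[Si](CC)(CC)CC)[C@@H]1C=O
F5 | step 11 | (E)-4-iodo-2-methylbut-3-en-2-ol | CC(C)(O)/C=C/I
F6 | step 7 | 7-methyl-1,4-dioxaspiro[4.5]dec-6-en-8-one | CC1=CC2(OCCO2)CCC1=O
F7 | step 7 | (8R)-7-methyl-1,4-dioxaspiro[4.5]dec-6-en-8-ol | CC1=CC2(OCCO2)CC[C@H]1O
F8 | step 7 | (4R)-4-hydroxy-3-methylcyclohex-2-en-1-one | CC1=CC(=O)CC[C@H]1O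
F9 | step 7 | [2-(cyclopent-3-en-1-yl)ethyl]magnesium iodide | I[Mg]CCC1CC=CC1
F10 | step 7 | (3S,4R)-3-[2-(cyclopent-3-en-1-yl)ethyl]-4-hydroxy-3-methylcyclohexan-1-one | C1=CCC(C1)CC[C@@]2(C)CC(=O)CC[C@H]2O
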